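(The earlier runs and the new flask are simulated with constants of no real substance; the scatter is artificial.)

Every mole of charged starting material stays on the books: c(starting material) + c(intermediate) + c(product) stays at the charge, so I kept a ledger of those entries. The catalyst is not among them: it turns over. Starting material is the limiting reagent. The question was how much reaches the last entry.

| flask | starting material | catalyst | temperature | remark | time |
|---|---|---|---|---|---|
| north-west | 0.024 M | 26 µM | −25 °C | run made earlier |  |
| east | 0.035 M | 26 µM | −10 °C | run made earlier |  |
| south-east | 0.047 M | 13 µM | −25 °C | run made earlier |  |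
| Sunday's | 0.047 M | 26 µM | −20 °C |  | 2.5 min |
| Wednesday's | 0.047 M | 26 µM | 0 °C |  | 2.5 min |
| Saturday's | 0.047 M | 26 µM |  | at 0 °C until 50 s, from then on at −20 °C | 2.5 min |

- north-west (time / min: product / %): 0.500: 0.8; 1.00: 1.8; 1.50: 1.3; 2.00: 3.1; 2.50: 3.5
- east (time / s: product / %): 10.0: 1.0; 15.0: 1.2; 25.0: 2.5; 50.0: 8.6; 90.0: 19.5
- south-east (time / min: product / %): 0.500: 1.3; 1.00: 1.2; 1.50: 1.1; 2.00: 1.4; 2.50: 1.7

(standard deviation of a reading: 0.5 percentage points)

* the flask that comes out highest in amount of product, in percent of the starting material charged, or "all alike" when all lie within 1.5 percentage points (Sunday's / Wednesday's / Saturday's / all alike)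
* product at the end, in percent of the starting material charged, Sunday's
* product at the end, in percent of the starting material charged, Wednesday's
* product at the end, in percent of the starting material charged, Saturday's

- on the list of suspects stand: starting material -> intermediate; catalyst <-> dormant form; catalyst + intermediate <-> catalyst + product

The first entry in the ledger was the lag. In the east run, product went from 2.5% at 25.0 s to 8.6% at 50.0 s, so material was waiting in intermediate. The south-east run, with 13 µM of catalyst and 0.047 M of starting material, gave 1.7% at its last reading, against 3.5% in the north-west run with 26 µM and 0.024 M. Two settings differ between those runs, so this was an assumption: I took percent product as independent of the charge, treated the steps as pseudo-first-order, and tied the pace to catalyst.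

For two equal steps in line, the early product fraction is half the square of pace times time. The north-west run gave a pace of 0.00176 s⁻¹, and the east run at 50.0 s gave 0.00829 s⁻¹. I drew ln(pace) straight against temperature and kept 0.00296 s⁻¹ as the cold pace, the constant of each equal step at −20 °C with 26 µM of catalyst. The same line gave 0.0233 s⁻¹ at 0 °C.

Then I filled in the books. For Sunday's I booked 9.82% as product, by the same square rule that gave the pace. For Wednesday's I booked 86.3%, by the full curve of two equal steps. For Saturday's I booked 32.4% at the change. I treated the remainder as intermediate moving at the cold pace, which closed my estimate for Saturday's at 49.7%. So I expected Wednesday's to come out highest.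

The forecast also chose Wednesday's, with 9% for Sunday's, 65% for Wednesday's and 35% for Saturday's, its Wednesday's figure cut “for possible reversibility or catalyst dormancy”.

The flasks gave 9.38% for Sunday's, 56.9% for Wednesday's and 37.4% for Saturday's, with Wednesday's highest.

    starting material → intermediate (k = 0.0590 s⁻¹, Ea = 75.0 kJ mol⁻¹)
    catalyst ⇌ dormant form (K = 2.40, k = 0.00960 s⁻¹, Ea = 80.0 kJ mol⁻¹, ΔH = −37.0 kJ mol⁻¹)
    catalyst + intermediate ⇌ catalyst + product (K = 14.0, k = 460 M⁻¹ s⁻¹, Ea = 41.0 kJ mol⁻¹, ΔH = −60.0 kJ mol⁻¹)
    (constants at 0 °C)

Wednesday's closed below my figure. With the dormant form struck out Wednesday's gives 75.9% instead of 56.9%, and left for 25.0 min it gives 93.1%, so dormancy and the time allowed are each a part of what holds its product down. I then scaled the cold pace by the free catalyst in Saturday's at 2.50 min, 61.7% of its charge, which gave 0.00182 s⁻¹. Applied to the intermediate and starting material still open in Saturday's, it booked 57.3% at 6.00 min, and Saturday's flask read 55.2% at that time.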